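## Structural features

The target joins three units in a row: a 5-methylcoumarin (a benzene ring fused to a 2-pyranone), an (E)-3-methylpent-2-ene-1,5-diyl chain bound through oxygen to C4 of the pyranone, and a 2,2-dimethyl-4-methylidenecyclohexanone bound through its C3. The only stereocentre is that ring CH (R). It stands between the quaternary gem-dimethyl carbon, which is α to the ketone, and the sp2 carbon that carries the exocyclic methylene. It cannot be lost by enolisation, but it is allylic, so any acid that moves the exocyclic double bond into the ring would erase it. The fragile groups are the 4-alkoxycoumarin (a vinylogous ester and an allyl vinyl ether, sensitive to acid, hydroxide and heat), the exocyclic alkene, and the geometry of the trisubstituted chain alkene. The real difficulty is the contiguous array quaternary carbon – stereocentre – methylene-bearing carbon in one ring with defined absolute configuration, together with the E alkene. The key step exploits the C(=CH2)–CH2 segment next to the stereocentre. It is what an isopropenyl group becomes when its CH2 terminus bonds to an aldehyde carbon and a methyl hydrogen is given up, and the stereocentre with its isopropenyl group and two-carbon arm is C4 of (S)-limonene. Tracing the atoms confirms that (S)-limonene, not its enantiomer, gives the required configuration; the descriptor changes from S to R along the way only because substituent priorities change.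

## Logic of the disconnections

**24 to 21 and 23.** The bond cut is the O–CH2 bond between the allylic carbon and the oxygen on C4 of the pyranone. It is the most fragile link in 24, and cutting it last keeps the lactone away from every organometallic, Lewis-acidic and reducing step. The cut separates the achiral aromatic part from the chiral terpenoid part. The forward step must alkylate the C4 oxygen (not the lactone carbonyl oxygen or C3), without allylic transposition, at or below room temperature.

**23 to 22.** The lactone O–C2 and C2–C3 bonds are cut, which removes the lactone carbonyl carbon. That carbon is a one-carbon electrophile inserted between the phenol oxygen and the acetyl methyl group of 22. The methyl group on the benzene ring is already in place in 22. The forward step needs C-acylation of the ketone enolate followed by ring closure onto the phenoxide.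

**21 to 18 (through 20 and 19).** No skeletal bond is cut. Going backwards, the hydroxyl of 21 is capped as a silyl ether (20) and an oxygen is put back on the CH2 next to the ketone (19, then 18). That oxygen is the trace of the aldehyde that closes the ring, and the adjacent ketone is what allows its reductive removal. The forward steps must cleave only this C–O bond, without reducing the ketone or moving either alkene, and must acylate the ketol before it can tautomerise.

**18 to 17 (key disconnection).** The ring bond between the two ring CH2 carbons is cut, and the exocyclic methylene is returned to a methyl group. This opens the only carbocycle and leaves an acyclic chain with one stereocentre, an isopropenyl group and a 1,2-dicarbonyl terminus. The forward step must react at the aldehyde and not the ketone, at the isopropenyl group and not the chain alkene, and must transfer a methyl hydrogen.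

**17 to 14 (through 16).** After both carbonyls are returned to the diol level (16), the bond between the terminal carbon and the carbinol carbon is cut. The 1,2-dicarbonyl is too reactive to carry, so its terminal carbon arrives late as a hydroxymethyl anion equivalent. This reduces the problem to a neopentyl aldehyde. The forward steps need addition to a hindered, non-enolisable aldehyde and a double oxidation that does not cleave the glycol.

**14 to 10 (through 12).** The two C–CH3 bonds at the carbon next to the functional carbon are cut, with aldehyde and nitrile interchanged. A nitrile is chosen over an ester because its small anion builds a quaternary carbon next to a tertiary one, and one reduction then gives the aldehyde. This removes the quaternary carbon. The forward step needs two complete methylations; the stereocentre is β to the nitrile and carries no acidic hydrogen.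

**10 to 7 (through 8).** No C–C bond is cut; nitrile, aldehyde and dimethyl acetal are interchanged. The acetal is the form in which this carbon is kept while the other chain end is built. The forward hydrolysis must spare the silyl ether, which is why a tert-butyldiphenylsilyl ether is used and not a tert-butyldimethylsilyl ether.

**7 to 3 and 4 (through 6 and 5).** The C=C bond of the trisubstituted alkene is cut, after the O–Si bond and the alcohol/ester interchange. The two-carbon oxygenated terminus comes from 4, and 3 is a plain methyl ketone. The forward olefination must favour the E isomer and tolerate the acetal.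

**3 to 1.** The ketone carbon and the acetal carbon are rejoined as the ring C=C of 1. Compound 1 supplies the stereocentre, the isopropenyl group and two arms that differ at their ends (methyl ketone and aldehyde). The forward step must cleave the trisubstituted alkene in preference to the 1,1-disubstituted one and must distinguish the aldehyde from the ketone.

## Other disconnections considered

**Alternative 1:** The cut is in the side chain, at the bond between the methyl-bearing alkene carbon and its methyl group and at the bond between the alkene CH and the CH2O carbon. In the forward sense the terminal alkyne A2 would be methylaluminated with AlMe3 under Cp2ZrCl2 catalysis and the alkenylalane trapped with formaldehyde to give the allylic alcohol A1.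
- In favour: syn addition fixes the E geometry by mechanism. On alkene geometry this is better than the phosphonate olefination of step 2, which relies on a preference and a separation. Two C–C bonds form in one operation.
- Against: the cut does not address the ring. The quaternary carbon, the stereocentre and the exocyclic methylene must all be present in A2 beforehand. AlMe3 and the zirconium species may move the exocyclic alkene. The ring oxygen is at the alcohol level, so desilylation and oxidation must follow the etherification, with the coumarin ether exposed to both.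
- Comparison: equal in mechanistic reliability, better in geometry control, poorer in step economy, because A2 needs a full ring synthesis plus a homologation to the alkyne. The idea is kept as the fallback for step 2.

**Alternative 2:** The cut is the ring bond between the methylene-bearing carbon and the ring CH. In the forward sense the aldehyde enoate A4 would cyclise under a chiral aminoindanol-derived triazolium carbene (intramolecular Stetter reaction) to the keto ester A3.
- In favour: the stereocentre is set by a catalyst, so either enantiomer is reachable without a chiral pool (better). The gem-dimethyl carbon comes from an achiral building block, so no double alkylation next to a stereocentre is needed (better). The ring oxygen is correctly placed from the start and nothing must be deoxygenated later (better).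
- Against: the acceptor carbon is neopentylic and aliphatic aldehydes are the less reactive partners, so rate and enantioselectivity are both uncertain. In A3 the new stereocentre is α to a ketone and may epimerise during the cyclisation or a later methylenation; in the chosen plan the stereocentre is never α to a carbonyl. The ester arm must still be extended by the C(CH3)=CH–CH2O unit, which brings back the geometry problem.
- Comparison: more flexible in absolute configuration, less secure in configuration once set, and not shorter, since A4 needs several steps and about eight more would follow A3.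

**Alternative 3:** The cut is the ring bond between the methylene-bearing carbon and the neighbouring ring CH2. The keto aldehyde A6 would come from the terpene-pool aldehyde A7 by reduction, silylation, oxidative cleavage of the ring alkene and α-methylenation. A secondary amine would convert its aldehyde into an enamine that adds to the tethered vinyl ketone (intramolecular Michael addition) to give the formyl ketone A5.
- In favour: A7 already holds the gem-dimethyl carbon next to the stereocentre, so the quaternary carbon is not made at all (better than step 7). The ketone sits on the right carbon and nothing is deoxygenated (better than steps 12 and 13). The conditions are mild and metal-free (equal or better).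
- Against: both enone carbons end up inside the new ring, a slower closure mode than an exo Michael addition, and a vinyl ketone with an aldehyde in the same molecule may polymerise. The formyl group must then be turned into the exocyclic methylene in three operations beside a ketone. The enantiomeric purity of A7 is usually lower than that of 1. The side chain stops at two carbons, so four more carbons and the E alkene are still to be added.
- Comparison: better in how the ring oxygen and the quaternary carbon are obtained, weaker in enantiopurity and ring-closure mode, and longer overall.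

Key step: step 11

Assumption: the carbinol carbons formed in steps 9 and 11 are carried as mixtures of epimers because steps 10 and 13 remove them, and ozone in step 1 is metered to one equivalent.

## Route

Step 1
Reactants: 1 (S)-(−)-limonene
Product: 3 (5S)-7,7-dimethoxy-5-(prop-1-en-2-yl)heptan-2-one, via keto aldehyde 2 (not isolated)
Conditions: O3 (1.0 equiv), CH2Cl2/MeOH, −78 °C; Me2S, −78 °C → rt; then p-TsOH (cat.), rt; NaHCO3
Reagents that add atoms: ozone, O=[O+][O-]; methanol, CO
Why: Ozonolysis with reductive work-up; the electron-richer trisubstituted ring alkene should consume the single equivalent of ozone before the isopropenyl group, and in acidic methanol only the aldehyde of 2 forms a dimethyl acetal because a methyl ketone acetalises far less readily. The stereocentre is not involved.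

Step 2
Reactants: 3 (5S)-7,7-dimethoxy-5-(prop-1-en-2-yl)heptan-2-one; 4 triethyl phosphonoacetate
Product: 5 ethyl (2E,6S)-8,8-dimethoxy-3-methyl-6-(prop-1-en-2-yl)oct-2-enoate
Conditions: NaH, THF, 0 °C → 45 °C
Reagents that add atoms: none
Why: Horner–Wadsworth–Emmons olefination of the methyl ketone, to which the acetal is inert; the E isomer (ester trans to the longer chain) is expected to predominate and the Z isomer is to be removed by chromatography here or after step 3.

Step 3
Reactants: 5 ethyl (2E,6S)-8,8-dimethoxy-3-methyl-6-(prop-1-en-2-yl)oct-2-enoate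
Product: 6 (2E,6S)-8,8-dimethoxy-3-methyl-6-(prop-1-en-2-yl)oct-2-en-1-ol
Conditions: i-Bu2AlH, CH2Cl2, −78 °C; aq. potassium sodium tartrate
Reagents that add atoms: none
Why: 1,2-Reduction of the unsaturated ester by i-Bu2AlH at low temperature gives the allylic alcohol without touching the acetal or the alkene geometry.

Step 4
Reactants: 6 (2E,6S)-8,8-dimethoxy-3-methyl-6-(prop-1-en-2-yl)oct-2-en-1-ol
Product: 7 tert-butyl{[(2E,6S)-8,8-dimethoxy-3-methyl-6-(prop-1-en-2-yl)oct-2-en-1-yl]oxy}diphenylsilane
Conditions: TBDPSCl, imidazole, CH2Cl2, 0 °C → rt
Reagents that add atoms: tert-butyl(chloro)diphenylsilane (TBDPSCl), CC(C)(C)[Si](Cl)(c1ccccc1)c1ccccc1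
Why: Standard silylation of a primary alcohol; the tert-butyldiphenylsilyl ether is chosen over the tert-butyldimethylsilyl ether because it must survive the aqueous acid of steps 5 and 8 and the Lewis acid of step 11.

Step 5
Reactants: 7 tert-butyl{[(2E,6S)-8,8-dimethoxy-3-methyl-6-(prop-1-en-2-yl)oct-2-en-1-yl]oxy}diphenylsilane
Product: 8 (3S,6E)-8-[(tert-butyldiphenylsilyl)oxy]-6-methyl-3-(prop-1-en-2-yl)oct-6-enal
Conditions: AcOH/THF/H2O (3:1:1), 40 °C
Reagents that add atoms: water, O
Why: Acid-catalysed acetal hydrolysis; aqueous acetic acid cleaves the dimethyl acetal of an aliphatic aldehyde under conditions that leave a primary tert-butyldiphenylsilyl ether and both alkenes intact. The stereocentre is β to the aldehyde and cannot epimerise.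

Step 6
Reactants: 8 (3S,6E)-8-[(tert-butyldiphenylsilyl)oxy]-6-methyl-3-(prop-1-en-2-yl)oct-6-enal
Product: 10 (3S,6E)-8-[(tert-butyldiphenylsilyl)oxy]-6-methyl-3-(prop-1-en-2-yl)oct-6-enenitrile, via aldoxime 9 (not isolated)
Conditions: NH2OH·HCl, pyridine, rt; then (CF3CO)2O, 0 °C → rt
Reagents that add atoms: hydroxylamine hydrochloride, NO.Cl
Why: Oxime formation followed by dehydration of its O-trifluoroacetate in the same flask is a standard aldehyde-to-nitrile conversion; the nitrile is chosen because its small linear anion is the best nucleophile for building the quaternary carbon in step 7.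

Step 7
Reactants: 10 (3S,6E)-8-[(tert-butyldiphenylsilyl)oxy]-6-methyl-3-(prop-1-en-2-yl)oct-6-enenitrile
Product: 12 (3R,6E)-8-[(tert-butyldiphenylsilyl)oxy]-2,2,6-trimethyl-3-(prop-1-en-2-yl)oct-6-enenitrile, via monomethyl nitrile 11 (not isolated)
Conditions: LiN(i-Pr)2 (commercial solution), THF, −78 °C; MeI; then LiN(i-Pr)2, −78 °C; MeI, −78 °C → rt
Reagents that add atoms: iodomethane, CI
Why: Two successive α-alkylations of the nitrile anion; the second builds the quaternary carbon next to the tertiary stereocentre, which the sterically undemanding nitrile anion tolerates. The stereocentre is β to the nitrile and has no acidic hydrogen; its descriptor becomes R only through a change of priorities.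

Step 8
Reactants: 12 (3R,6E)-8-[(tert-butyldiphenylsilyl)oxy]-2,2,6-trimethyl-3-(prop-1-en-2-yl)oct-6-enenitrile
Product: 14 (3R,6E)-8-[(tert-butyldiphenylsilyl)oxy]-2,2,6-trimethyl-3-(prop-1-en-2-yl)oct-6-enal, via N-aluminio aldimine 13 (not isolated)
Conditions: i-Bu2AlH, toluene, −78 → 0 °C; then cold 1 M aq. HCl, 0 °C
Reagents that add atoms: water, O
Why: Partial reduction of a nitrile by i-Bu2AlH stops at the N-aluminio aldimine, which brief cold aqueous acid hydrolyses to the aldehyde; the product has no α-hydrogen and cannot enolise.

Step 9
Reactants: 14 (3R,6E)-8-[(tert-butyldiphenylsilyl)oxy]-2,2,6-trimethyl-3-(prop-1-en-2-yl)oct-6-enal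
Product: 16 (4R,7E)-9-[(tert-butyldiphenylsilyl)oxy]-3,3,7-trimethyl-4-(prop-1-en-2-yl)non-7-ene-1,2-diol, via hydroxy silane 15 (not isolated)
Conditions: (i-PrO)Me2SiCH2MgCl (from ClCH2SiMe2(Oi-Pr), Mg), THF, 0 °C → rt; then 30% H2O2, KF, KHCO3, THF/MeOH, rt
Reagents that add atoms: (isopropoxydimethylsilyl)methylmagnesium chloride, CC(C)O[Si](C)(C)C[Mg]Cl; hydrogen peroxide, OO
Why: Tamao nucleophilic hydroxymethylation: the silylmethyl Grignard reagent has no β-hydrogen, so it adds to the hindered aldehyde without reducing it, and the C–Si bond of 15 is then oxidised to the primary alcohol by H2O2 and fluoride. The new carbinol centre is formed without control because step 10 removes it.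

Step 10
Reactants: 16 (4R,7E)-9-[(tert-butyldiphenylsilyl)oxy]-3,3,7-trimethyl-4-(prop-1-en-2-yl)non-7-ene-1,2-diol
Product: 17 (4R,7E)-9-[(tert-butyldiphenylsilyl)oxy]-3,3,7-trimethyl-2-oxo-4-(prop-1-en-2-yl)non-7-enal
Conditions: (COCl)2, DMSO, CH2Cl2, −78 °C; Et3N, −78 → 0 °C; azeotropic drying (toluene)
Reagents that add atoms: none
Why: Swern oxidation with excess activated DMSO oxidises both hydroxyls without cleaving the glycol C–C bond, since no cyclic glycol ester is involved. The dicarbonyl product has no α-hydrogen for triethylamine to remove; it is dried and used at once because it hydrates readily.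

Step 11
Reactants: 17 (4R,7E)-9-[(tert-butyldiphenylsilyl)oxy]-3,3,7-trimethyl-2-oxo-4-(prop-1-en-2-yl)non-7-enal
Product: 18 (3R)-3-[(3E)-5-[(tert-butyldiphenylsilyl)oxy]-3-methylpent-3-en-1-yl]-6-hydroxy-2,2-dimethyl-4-methylidenecyclohexan-1-one
Conditions: Me2AlCl (2 equiv), CH2Cl2 (0.01 M), −78 → −40 °C; aq. potassium sodium tartrate
Reagents that add atoms: none
Why: Intramolecular carbonyl-ene reaction of type 2: Me2AlCl binds the aldehyde oxygen of the 1,2-dicarbonyl unit, the CH2 terminus of the isopropenyl group attacks the aldehyde carbon, and a hydrogen of the isopropenyl methyl group passes to oxygen through a six-membered transition state, so the former methyl carbon becomes the exocyclic methylene. The closest known reactions are the Me2AlCl-promoted type 2 cyclisations of 5-methylhex-5-enals to 3-methylenecyclohexanols and the ene reactions of glyoxylates and glyoxals, which show that a carbonyl-activated aldehyde is a very good enophile. The six-membered ring closes by joining the alkene terminus to the aldehyde carbon; both alkene carbons end up in the ring (endo with respect to the alkene) and the oxygen stays outside it (exo with respect to the carbonyl). The only new stereocentre is the carbinol carbon, left uncontrolled because step 13 removes it, while the ring CH keeps the configuration brought from 1 because none of its bonds is made or broken. Selectivity for the aldehyde over the ketone is secured by the quaternary carbon that shields the ketone and by the strained five-membered type 2 transition state that closure onto the ketone would need. The chain alkene does not compete because it could only close a seven- or eight-membered ring and is deactivated by its allylic oxygen. The methyl hydrogen is transferred, and not the ring-CH hydrogen, because that CH lies in the forming ring and cannot reach the oxygen; Me2AlCl also removes protons as methane, which suppresses cationic migration of the new double bond into the ring. The reaction is run cold and dilute to avoid methyl transfer from aluminium and intermolecular reaction.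

Step 12
Reactants: 18 (3R)-3-[(3E)-5-[(tert-butyldiphenylsilyl)oxy]-3-methylpent-3-en-1-yl]-6-hydroxy-2,2-dimethyl-4-methylidenecyclohexan-1-one
Product: 19 (4R)-4-[(3E)-5-[(tert-butyldiphenylsilyl)oxy]-3-methylpent-3-en-1-yl]-3,3-dimethyl-5-methylidene-2-oxocyclohexyl acetate
Conditions: Ac2O, pyridine, DMAP (cat.), CH2Cl2, 0 °C
Reagents that add atoms: acetic anhydride, CC(=O)OC(C)=O
Why: DMAP-catalysed acylation of the secondary hydroxyl at 0 °C is faster than enolisation of the α-hydroxy ketone, so the ketol is fixed before it can tautomerise; the acetate is the leaving group for step 13.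

Step 13
Reactants: 19 (4R)-4-[(3E)-5-[(tert-butyldiphenylsilyl)oxy]-3-methylpent-3-en-1-yl]-3,3-dimethyl-5-methylidene-2-oxocyclohexyl acetate
Product: 20 (3R)-3-[(3E)-5-[(tert-butyldiphenylsilyl)oxy]-3-methylpent-3-en-1-yl]-2,2-dimethyl-4-methylidenecyclohexan-1-one
Conditions: SmI2 (2.5 equiv), THF/MeOH, −78 °C
Reagents that add atoms: none
Why: Reductive cleavage of an α-acyloxy ketone by SmI2: two single-electron transfers from divalent samarium give a ketyl that expels acetate and then a samarium enolate, which methanol protonates at carbon. Isolated alkenes, the silyl ether and the ketone are not reduced under these conditions, and the carbinol centre of step 11 disappears.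

Step 14
Reactants: 20 (3R)-3-[(3E)-5-[(tert-butyldiphenylsilyl)oxy]-3-methylpent-3-en-1-yl]-2,2-dimethyl-4-methylidenecyclohexan-1-one
Product: 21 (3R)-3-[(3E)-5-hydroxy-3-methylpent-3-en-1-yl]-2,2-dimethyl-4-methylidenecyclohexan-1-one
Conditions: Bu4NF, AcOH, THF, 0 °C → rt
Reagents that add atoms: none
Why: Fluoride cleaves the Si–O bond; buffering with acetic acid keeps the medium from becoming basic enough to enolise the ketone or move the exocyclic alkene.

Step 15
Reactants: 22 2'-hydroxy-6'-methylacetophenone
Product: 23 4-hydroxy-5-methyl-2H-chromen-2-one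
Conditions: NaH, (EtO)2CO, toluene, 100 °C; then aq. HCl
Reagents that add atoms: diethyl carbonate, CCOC(=O)OCC
Why: C-Acylation of the methyl ketone enolate with diethyl carbonate and lactonisation onto the phenoxide (a Claisen-type condensation) is the standard route from 2'-hydroxyacetophenones to 4-hydroxycoumarins.

Step 16
Reactants: 21 (3R)-3-[(3E)-5-hydroxy-3-methylpent-3-en-1-yl]-2,2-dimethyl-4-methylidenecyclohexan-1-one; 23 4-hydroxy-5-methyl-2H-chromen-2-one
Product: 24 4-{[(2E)-5-[(1R)-2,2-dimethyl-6-methylidene-3-oxocyclohexyl]-3-methylpent-2-en-1-yl]oxy}-5-methyl-2H-chromen-2-one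
Conditions: PPh3, DIAD, THF, 0 °C → rt
Reagents that add atoms: none
Why: Mitsunobu reaction: the acidic 4-hydroxyl of 23 (a vinylogous carboxylic acid) protonates the phosphine–azodicarboxylate betaine and its oxygen displaces the primary allylic alkoxyphosphonium at CH2, which leaves the E alkene and the stereocentre untouched. Alkylation at the C4 oxygen gives the conjugated 4-alkoxycoumarin, and room temperature stays below the onset of Claisen rearrangement.

## Compound list

1 | (S)-(−)-limonene, (4S)-1-methyl-4-(prop-1-en-2-yl)cyclohex-1-ene | CC1=CC[C@H](CC1)C(C)=C | starting material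
2 | (3S)-6-oxo-3-(prop-1-en-2-yl)heptanal | O=CC[C@@H](C(C)=C)CCC(C)=O | intermediate
3 | (5S)-7,7-dimethoxy-5-(prop-1-en-2-yl)heptan-2-one | COC(OC)C[C@@H](C(C)=C)CCC(C)=O | intermediate
4 | triethyl phosphonoacetate | CCOC(=O)CP(=O)(OCC)OCC | starting material
5 | ethyl (2E,6S)-8,8-dimethoxy-3-methyl-6-(prop-1-en-2-yl)oct-2-enoate | COC(OC)C[C@@H](C(C)=C)CC/C(C)=C/C(=O)OCC | intermediate
6 | (2E,6S)-8,8-dimethoxy-3-methyl-6-(prop-1-en-2-yl)oct-2-en-1-ol | COC(OC)C[C@@H](C(C)=C)CC/C(C)=C/CO | intermediate
7 | tert-butyl{[(2E,6S)-8,8-dimethoxy-3-methyl-6-(prop-1-en-2-yl)oct-2-en-1-yl]oxy}diphenylsilane | COC(OC)C[C@@H](C(C)=C)CC/C(C)=C/CO[Si](c1ccccc1)(c1ccccc1)C(C)(C)C | intermediate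
8 | (3S,6E)-8-[(tert-butyldiphenylsilyl)oxy]-6-methyl-3-(prop-1-en-2-yl)oct-6-enal | O=CC[C@@H](C(C)=C)CC/C(C)=C/CO[Si](c1ccccc1)(c1ccccc1)C(C)(C)C | intermediate
9 | (3S,6E)-8-[(tert-butyldiphenylsilyl)oxy]-6-methyl-3-(prop-1-en-2-yl)oct-6-enal oxime (both C=N isomers) | ON=CC[C@@H](C(C)=C)CC/C(C)=C/CO[Si](c1ccccc1)(c1ccccc1)C(C)(C)C | intermediate
10 | (3S,6E)-8-[(tert-butyldiphenylsilyl)oxy]-6-methyl-3-(prop-1-en-2-yl)oct-6-enenitrile | N#CC[C@@H](C(C)=C)CC/C(C)=C/CO[Si](c1ccccc1)(c1ccccc1)C(C)(C)C | intermediate
11 | (3S,6E)-8-[(tert-butyldiphenylsilyl)oxy]-2,6-dimethyl-3-(prop-1-en-2-yl)oct-6-enenitrile (both C2 epimers) | N#CC(C)[C@@H](C(C)=C)CC/C(C)=C/CO[Si](c1ccccc1)(c1ccccc1)C(C)(C)C | intermediate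
12 | (3R,6E)-8-[(tert-butyldiphenylsilyl)oxy]-2,2,6-trimethyl-3-(prop-1-en-2-yl)oct-6-enenitrile | N#CC(C)(C)[C@@H](C(C)=C)CC/C(C)=C/CO[Si](c1ccccc1)(c1ccccc1)C(C)(C)C | intermediate
13 | N-(diisobutylaluminio) (3R,6E)-8-[(tert-butyldiphenylsilyl)oxy]-2,2,6-trimethyl-3-(prop-1-en-2-yl)oct-6-en-1-imine | CC(C)C[Al](CC(C)C)N=CC(C)(C)[C@@H](C(C)=C)CC/C(C)=C/CO[Si](c1ccccc1)(c1ccccc1)C(C)(C)C | intermediate
14 | (3R,6E)-8-[(tert-butyldiphenylsilyl)oxy]-2,2,6-trimethyl-3-(prop-1-en-2-yl)oct-6-enal | O=CC(C)(C)[C@@H](C(C)=C)CC/C(C)=C/CO[Si](c1ccccc1)(c1ccccc1)C(C)(C)C | intermediate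
15 | (4R,7E)-9-[(tert-butyldiphenylsilyl)oxy]-1-[dimethyl(propan-2-yloxy)silyl]-3,3,7-trimethyl-4-(prop-1-en-2-yl)non-7-en-2-ol (both C2 epimers) | CC(C)O[Si](C)(C)CC(O)C(C)(C)[C@@H](C(C)=C)CC/C(C)=C/CO[Si](c1ccccc1)(c1ccccc1)C(C)(C)C | intermediate
16 | (4R,7E)-9-[(tert-butyldiphenylsilyl)oxy]-3,3,7-trimethyl-4-(prop-1-en-2-yl)non-7-ene-1,2-diol (both C2 epimers) | OCC(O)C(C)(C)[C@@H](C(C)=C)CC/C(C)=C/CO[Si](c1ccccc1)(c1ccccc1)C(C)(C)C | intermediate
17 | (4R,7E)-9-[(tert-butyldiphenylsilyl)oxy]-3,3,7-trimethyl-2-oxo-4-(prop-1-en-2-yl)non-7-enal | O=CC(=O)C(C)(C)[C@@H](C(C)=C)CC/C(C)=C/CO[Si](c1ccccc1)(c1ccccc1)C(C)(C)C | intermediate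
18 | (3R)-3-[(3E)-5-[(tert-butyldiphenylsilyl)oxy]-3-methylpent-3-en-1-yl]-6-hydroxy-2,2-dimethyl-4-methylidenecyclohexan-1-one (both C6 epimers) | C=C1CC(O)C(=O)C(C)(C)[C@@H]1CC/C(C)=C/CO[Si](c1ccccc1)(c1ccccc1)C(C)(C)C | intermediate
19 | (4R)-4-[(3E)-5-[(tert-butyldiphenylsilyl)oxy]-3-methylpent-3-en-1-yl]-3,3-dimethyl-5-methylidene-2-oxocyclohexyl acetate (both C1 epimers) | C=C1CC(OC(C)=O)C(=O)C(C)(C)[C@@H]1CC/C(C)=C/CO[Si](c1ccccc1)(c1ccccc1)C(C)(C)C | intermediate
20 | (3R)-3-[(3E)-5-[(tert-butyldiphenylsilyl)oxy]-3-methylpent-3-en-1-yl]-2,2-dimethyl-4-methylidenecyclohexan-1-one | C=C1CCC(=O)C(C)(C)[C@@H]1CC/C(C)=C/CO[Si](c1ccccc1)(c1ccccc1)C(C)(C)C | intermediate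
21 | (3R)-3-[(3E)-5-hydroxy-3-methylpent-3-en-1-yl]-2,2-dimethyl-4-methylidenecyclohexan-1-one | C=C1CCC(=O)C(C)(C)[C@@H]1CC/C(C)=C/CO | intermediate
22 | 2'-hydroxy-6'-methylacetophenone | CC(=O)c1c(C)cccc1O | starting material
23 | 4-hydroxy-5-methyl-2H-chromen-2-one | Cc1cccc2oc(=O)cc(O)c12 | intermediate
24 | 4-{[(2E)-5-[(1R)-2,2-dimethyl-6-methylidene-3-oxocyclohexyl]-3-methylpent-2-en-1-yl]oxy}-5-methyl-2H-chromen-2-one | C=C1CCC(=O)C(C)(C)[C@@H]1CC/C(C)=C/COc1cc(=O)oc2cccc(C)c12 | target

## Step count and least certain steps

Total step count: 16. Longest linear sequence: 15 steps (steps 1 to 14 and step 16, from 1). The branch to 23 is one step (step 15).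

**Step 11 (key step).** The 1,2-dicarbonyl unit may hydrate or self-condense before it cyclises. Aluminium may transfer a methyl group to the activated aldehyde. The closure may turn stepwise and cationic, with chloride capture or migration of the new double bond into the ring. The product ketol may tautomerise through its enediol under the Lewis acid. The fallback avoids the dicarbonyl enophile and uses a plain α-silyloxy aldehyde. From 16, silylation of both hydroxyls (Et3SiOTf, 2,6-lutidine) would give the bis(triethylsilyl) ether F1. Swern conditions, which oxidise a primary triethylsilyl ether directly and leave the secondary one, would give the α-silyloxy aldehyde F2. The same Me2AlCl type 2 ene closure on this simple aldehyde would give the cyclohexanol F3, and acetylation would give the acetate F4. Mild acid (PPTS, MeOH, 0 °C) would free the neopentyl hydroxyl in the hydroxy acetate F5. Dess–Martin oxidation of F5 rejoins the route at 19.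

**Step 10.** Oxidation of the hindered secondary hydroxyl may stall, and the product may hydrate or oligomerise during work-up, so that the enophile reaches step 11 impure. The fallback brings in the terminal carbon already at the aldehyde oxidation level. From 14, addition of 2-lithio-1,3-dithiane would give the dithianyl carbinol F6. Oxidation (SO3·pyridine, DMSO, i-Pr2NEt) would give the acyl dithiane F7. Alkylative hydrolysis (MeI, CaCO3, aq. MeCN), which tolerates alkenes, rejoins the route at 17.

**Step 2.** The olefination of a methyl ketone may show poor geometric selectivity, and separating the isomers costs material. The fallback sets the geometry by syn carbometalation. From 3, the kinetic enolate (LiN(i-Pr)2, −78 °C) would be trapped with ClP(O)(OEt)2 as the enol phosphate F8. Two further equivalents of LiN(i-Pr)2 would eliminate it to the terminal alkyne F9. Methylalumination with AlMe3 under Cp2ZrCl2 catalysis (water-accelerated, low temperature, to spare the acetal), then trapping of the alkenylalane with paraformaldehyde, rejoins the route at 6 as the E isomer only.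

**Step 16.** The ambident coumarin anion may be alkylated at the lactone carbonyl oxygen or at C3, and the allylic terminus may be attacked with transposition. The fallback forms the aryl–oxygen bond in place of the allyl–oxygen bond, which fixes the site of attachment. From 23, POCl3 with Et3N would give the chlorocoumarin F10. The sodium alkoxide of 21 (one equivalent of NaH, THF, 0 °C) would add to C4 and expel chloride to give 24.

**Step 1.** Ozone may also attack the isopropenyl group, and acetalisation may be incomplete or extend to the ketone. The fallback separates alkene selection from cleavage. From 1, mCPBA (CH2Cl2, 0 °C) would epoxidise only the trisubstituted alkene to limonene 1,2-oxide F11. H5IO6 in aq. THF would open and cleave it to 2, and MeOH with catalytic p-TsOH rejoins the route at 3.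

## Further compounds

F1 | step 11 | (4R,7E)-9-[(tert-butyldiphenylsilyl)oxy]-3,3,7-trimethyl-4-(prop-1-en-2-yl)-1,2-bis[(triethylsilyl)oxy]non-7-ene (both C2 epimers) | CC[Si](CC)(CC)OCC(O[Si](CC)(CC)CC)C(C)(C)[C@@H](C(C)=C)CC/C(C)=C/CO[Si](c1ccccc1)(c1ccccc1)C(C)(C)C
F2 | step 11 | (4R,7E)-9-[(tert-butyldiphenylsilyl)oxy]-3,3,7-trimethyl-4-(prop-1-en-2-yl)-2-[(triethylsilyl)oxy]non-7-enal (both C2 epimers) | O=CC(O[Si](CC)(CC)CC)C(C)(C)[C@@H](C(C)=C)CC/C(C)=C/CO[Si](c1ccccc1)(c1ccccc1)C(C)(C)C
F3 | step 11 | (4R)-4-[(3E)-5-[(tert-butyldiphenylsilyl)oxy]-3-methylpent-3-en-1-yl]-3,3-dimethyl-5-methylidene-2-[(triethylsilyl)oxy]cyclohexan-1-ol (mixture at C1 and C2) | C=C1CC(O)C(O[Si](CC)(CC)CC)C(C)(C)[C@@H]1CC/C(C)=C/CO[Si](c1ccccc1)(c1ccccc1)C(C)(C)C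
F4 | step 11 | (4R)-4-[(3E)-5-[(tert-butyldiphenylsilyl)oxy]-3-methylpent-3-en-1-yl]-3,3-dimethyl-5-methylidene-2-[(triethylsilyl)oxy]cyclohexyl acetate (mixture at C1 and C2) | C=C1CC(OC(C)=O)C(O[Si](CC)(CC)CC)C(C)(C)[C@@H]1CC/C(C)=C/CO[Si](c1ccccc1)(c1ccccc1)C(C)(C)C
F5 | step 11 | (4R)-4-[(3E)-5-[(tert-butyldiphenylsilyl)oxy]-3-methylpent-3-en-1-yl]-2-hydroxy-3,3-dimethyl-5-methylidenecyclohexyl acetate (mixture at C1 and C2) | C=C1CC(OC(C)=O)C(O)C(C)(C)[C@@H]1CC/C(C)=C/CO[Si](c1ccccc1)(c1ccccc1)C(C)(C)C
F6 | step 10 | (3R,6E)-8-[(tert-butyldiphenylsilyl)oxy]-1-(1,3-dithian-2-yl)-2,2,6-trimethyl-3-(prop-1-en-2-yl)oct-6-en-1-ol (both C1 epimers) | OC(C1SCCCS1)C(C)(C)[C@@H](C(C)=C)CC/C(C)=C/CO[Si](c1ccccc1)(c1ccccc1)C(C)(C)C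
F7 | step 10 | (3R,6E)-8-[(tert-butyldiphenylsilyl)oxy]-1-(1,3-dithian-2-yl)-2,2,6-trimethyl-3-(prop-1-en-2-yl)oct-6-en-1-one | O=C(C1SCCCS1)C(C)(C)[C@@H](C(C)=C)CC/C(C)=C/CO[Si](c1ccccc1)(c1ccccc1)C(C)(C)C
F8 | step 2 | diethyl (5S)-7,7-dimethoxy-5-(prop-1-en-2-yl)hept-1-en-2-yl phosphate | COC(OC)C[C@@H](C(C)=C)CCC(=C)OP(=O)(OCC)OCC
F9 | step 2 | (5S)-7,7-dimethoxy-5-(prop-1-en-2-yl)hept-1-yne | COC(OC)C[C@@H](C(C)=C)CCC#C
F10 | step 16 | 4-chloro-5-methyl-2H-chromen-2-one | Cc1cccc2oc(=O)cc(Cl)c12
F11 | step 1 | (4S)-1-methyl-4-(prop-1-en-2-yl)-7-oxabicyclo[4.1.0]heptane (limonene 1,2-oxide, both epoxide diastereomers) | CC12CC[C@@H](CC1O2)C(C)=C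
A1 | alternative 1 | (2E)-5-[(1R,3S)-3-[(tert-butyldimethylsilyl)oxy]-2,2-dimethyl-6-methylidenecyclohexyl]-3-methylpent-2-en-1-ol | C=C1CC[C@H](O[Si](C)(C)C(C)(C)C)C(C)(C)[C@@H]1CC/C(C)=C/CO
A2 | alternative 1 | tert-butyl{[(1S,3R)-3-(but-3-yn-1-yl)-2,2-dimethyl-4-methylidenecyclohexyl]oxy}dimethylsilane | C=C1CC[C@H](O[Si](C)(C)C(C)(C)C)C(C)(C)[C@@H]1CCC#C
A3 | alternative 2 | ethyl [(7S)-6,6-dimethyl-8-oxo-1,4-dioxaspiro[4.5]dec-7-yl]acetate | O=C1CCC2(OCCO2)C(C)(C)[C@@H]1CC(=O)OCC
A4 | alternative 2 | ethyl (2E)-4-methyl-4-[2-(3-oxopropyl)-1,3-dioxolan-2-yl]pent-2-enoate | O=CCCC1(OCCO1)C(C)(C)/C=C/C(=O)OCC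
A5 | alternative 3 | (2R)-2-{2-[(tert-butyldimethylsilyl)oxy]ethyl}-3,3-dimethyl-4-oxocyclohexane-1-carbaldehyde (both C1 epimers) | O=CC1CCC(=O)C(C)(C)[C@@H]1CCO[Si](C)(C)C(C)(C)C
A6 | alternative 3 | (3R)-3-{2-[(tert-butyldimethylsilyl)oxy]ethyl}-4,4-dimethyl-5-oxohept-6-enal | C=CC(=O)C(C)(C)[C@@H](CC=O)CCO[Si](C)(C)C(C)(C)C
A7 | alternative 3 | 2-[(1S)-2,2,3-trimethylcyclopent-3-en-1-yl]acetaldehyde | CC1=CC[C@@H](CC=O)C1(C)C
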